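**Retrosynthetic overview**
1. The last C–C bond, between the side-chain carbinol carbon and its methyl-bearing neighbour, comes from a syn boron aldol of pentan-3-one with a 2-substituted acrolein. Before that, the 2-methoxy-3,5-dimethyl-4-pyranone is grown on the quaternary ring carbon from a neopentyl aldehyde and a β-keto ester dianion.
2. That aldehyde comes from a cis-fused epoxy γ-lactone. The lactone acyl carbon becomes the aldehyde (pyranone anchor); the lactone carbinol carbon becomes, after oxidation and methylenation, the methylene-bearing side-chain carbon.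
3. Feature that carries the strategy: the carbocycle C1–C6 (C1 = CH with the side chain; C2/C3 = epoxide, methyl on C2; C4(Me)=C5H; C6 = quaternary carbon with methyl and pyranone) is a masked cyclohexa-1,3-diene. It has methyls on alternate carbons (C2, C4) and two adjacent sp3 carbons (C6, C1) whose carbon arms are cis.
4. This pattern is cut at C1–C2 and C5–C6 into 3,5-dimethyl-2-pyranone and a chiral-pool 3-methylbutenolide (Diels–Alder reaction, then loss of CO2).
5. Ring order: butenolide (kept as the cis-fused γ-lactone) → bridged lactone and carbocycle in one event → cyclohexadiene by loss of CO2 → epoxide → γ-lactone opened → 4-pyranone.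

Key step: step 6

Assumption: the (+)-Ipc2BOTf antipode (from (−)-α-pinene) is taken to send the (Z)-enolate of an ethyl ketone to the Re face of a 2-substituted acrolein, the same facial sense as the allylboranes of that isopinocampheyl series; a trial with methacrolein would confirm this, and the other antipode would be used if the sense were reversed.

Convention: in the monocyclic compounds the ring atoms are called C1–C6 as in line 3 of the overview; the epoxide oxygen is anti to the two cis carbon arms on C1 and C6.

**Step 1**
Reactants: 1 (S)-5-(hydroxymethyl)dihydrofuran-2(3H)-one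
Product: 2 (S)-5-[(tert-butyldiphenylsilyl)oxymethyl]dihydrofuran-2(3H)-one
Conditions: TBDPSCl, imidazole, DMF, 0 °C to rt
Reagents that add atoms: tert-butyl(chloro)diphenylsilane, CC(C)(C)[Si](Cl)(c1ccccc1)c1ccccc1
Why: Imidazole-assisted silylation of the primary alcohol installs the bulky ether that later shields one face of the butenolide, and the stereocentre is not touched.

**Step 2**
Reactants: 2 (S)-5-[(tert-butyldiphenylsilyl)oxymethyl]dihydrofuran-2(3H)-one
Product: 4 (3R,5S)-5-[(tert-butyldiphenylsilyl)oxymethyl]-3-methyldihydrofuran-2(3H)-one (trans; the minor C3 epimer is carried along), via lithium enolate 3 (not isolated)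
Conditions: LiN(iPr)2, THF, −78 °C; MeI, −78 to −40 °C
Reagents that add atoms: iodomethane, CI
Why: Enolate alkylation, in which the lithium enolate should be methylated mainly anti to the C5 substituent; the new C3 centre is of no consequence because it becomes sp2 in step 4.

**Step 3**
Reactants: 4 (3R,5S)-5-[(tert-butyldiphenylsilyl)oxymethyl]-3-methyldihydrofuran-2(3H)-one
Product: 6 (3R,5S)-5-[(tert-butyldiphenylsilyl)oxymethyl]-3-methyl-3-(phenylselanyl)dihydrofuran-2(3H)-one (selenium anti to the silyloxymethyl group), via lithium enolate 5 (not isolated)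
Conditions: LiN(iPr)2, THF, −78 °C; PhSeBr, −78 °C
Reagents that add atoms: benzeneselenenyl bromide, Br[Se]c1ccccc1
Why: α-Selenenylation of the lactone enolate by electrophilic selenium transfer, the selenium entering anti to the silyloxymethyl group, which leaves a ring hydrogen at C4 syn to selenium for the elimination.

**Step 4**
Reactants: 6 (3R,5S)-5-[(tert-butyldiphenylsilyl)oxymethyl]-3-methyl-3-(phenylselanyl)dihydrofuran-2(3H)-one
Product: 8 (S)-5-[(tert-butyldiphenylsilyl)oxymethyl]-3-methylfuran-2(5H)-one (fragment 1; dienophile), via selenoxide 7 (not isolated)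
Conditions: 30% H2O2, pyridine, CH2Cl2, 0 °C to rt
Reagents that add atoms: none
Why: Oxidation to the selenoxide and syn β-elimination (selenoxide elimination) toward the ring CH2 should give the endocyclic trisubstituted butenolide without touching the C5 stereocentre, any exocyclic methylene isomer being removed by chromatography.

**Step 5**
Reactants: 9 3,5-dibromo-2H-pyran-2-one
Product: 10 3,5-dimethyl-2H-pyran-2-one (fragment 2; diene)
Conditions: Me4Sn (4 equiv), Pd(PPh3)4 (10 mol %), CuI (20 mol %), DMF, 90 °C, sealed tube
Reagents that add atoms: tetramethylstannane, C[Sn](C)(C)C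
Why: Twofold Stille methyl cross-coupling at both C(sp2)–Br bonds under zerovalent palladium catalysis, with CuI to speed transmetalation at the slower C5 position, under neutral conditions that the base-sensitive pyranone tolerates.

**Step 6**
Reactants: 8 (S)-5-[(tert-butyldiphenylsilyl)oxymethyl]-3-methylfuran-2(5H)-one; 10 3,5-dimethyl-2H-pyran-2-one
Product: 12 cis-fused diene lactone (3S)-3-[(tert-butyldiphenylsilyl)oxymethyl]-4,6,7a-trimethyl-3a,7a-dihydroisobenzofuran-1(3H)-one (silyloxymethyl group anti to the carbocycle), via bridged lactone adduct 11 (not isolated)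
Conditions: 10 (4 equiv), BHT, CH2Cl2, 12 kbar, 50 °C; then PhMe, 110 °C
Reagents that add atoms: none
Why: Diels–Alder cycloaddition of the pyranone diene (C3 to C6) across the butenolide C3=C4 bond forms the bonds pyranone C3–butenolide C4 (β-carbon) and pyranone C6–butenolide C3 (methyl-bearing α-carbon) to give bridged lactone 11, whose retro-[4+2] loss of CO2 on heating leaves cyclohexa-1,3-diene 12 with both ring methyls in place. The closest known reaction type is the thermal or high-pressure cycloaddition of alkyl 2-pyranones to alkenes followed by extrusion of CO2, together with the anti-selective cycloaddition of dienes to 5-substituted butenolides. The six-membered carbocycle is closed by a concerted, suprafacial intermolecular [4+2] cycloaddition (two C–C bonds at once), the bridging lactone ring made in the same event is reopened by cycloreversion, and the five-membered lactone of 8 survives as the cis-fused ring. The quaternary carbon and the neighbouring CH are set together, cis by the suprafacial addition and in the absolute sense by approach of the diene to the face of 8 anti to the silyloxymethyl group on the (S) stereocentre, while the endo/exo and pyranone-face isomers of 11 differ only at the bridge and converge on 12. The step needs regio- and face selectivity: the orientation shown joins each methyl-bearing carbon to a CH carbon, whereas the reverse one would have to bond the methyl-bearing C3 of 10 to the methyl-bearing α-carbon of 8, and the polarity of the partners (C3 is a carbon of a 2-pyranone that electrophiles attack, the β-carbon is the electrophilic end of 8) points the same way, although the ring methyls weaken this electronic bias so that the steric term must decide; the bulky silyl ether secures the face. The quaternary carbon prevents aromatisation, and the hindered diene 12 should not add a second butenolide.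

**Step 7**
Reactants: 12 cis-fused diene lactone
Product: 13 vinyl epoxide lactone (4,5-epoxide of 12; epoxide oxygen on the convex face, anti to the lactone ring)
Conditions: dimethyldioxirane (1.1 equiv), acetone/CH2Cl2, −40 to 0 °C
Reagents that add atoms: dimethyldioxirane, CC1(C)OO1
Why: Electrophilic epoxidation by concerted oxygen transfer from the dioxirane, which should take the C4=C5 bond (the C6=C7 bond is flanked by the quaternary carbon and deactivated by the allylic lactone carbonyl) from the convex face of the cis-fused bicycle, anti to both carbon arms, setting both epoxide carbons under neutral conditions that the vinyl epoxide tolerates.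

**Step 8**
Reactants: 13 vinyl epoxide lactone
Product: 14 hydroxy Weinreb amide (C6 carries methyl and C(=O)N(OMe)Me; C1 carries the CH(OH)CH2OSi(tBu)Ph2 arm)
Conditions: MeONHMe·HCl, iPrMgCl, THF, −20 to 0 °C; aq NH4Cl
Reagents that add atoms: N,O-dimethylhydroxylamine hydrochloride, CNOC.Cl
Why: Lactone aminolysis by the chloromagnesium amide (Weinreb amide formation) opens the cis-fused lactone at the acyl carbon without a Lewis acid, so the vinyl epoxide should survive, and the crude hydroxy amide is oxidised at once to forestall relactonisation.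

**Step 9**
Reactants: 14 hydroxy Weinreb amide
Product: 15 keto Weinreb amide (C1 arm is C(=O)CH2OSi(tBu)Ph2)
Conditions: Dess–Martin periodinane, NaHCO3, CH2Cl2, 0 °C to rt
Reagents that add atoms: none
Why: Dess–Martin oxidation under bicarbonate buffer converts the secondary alcohol into the ketone, which erases the carbinol stereocentre inherited from 1 and blocks relactonisation, while the neutral medium avoids β-elimination of the epoxide from the β,γ-epoxy ketone.

**Step 10**
Reactants: 15 keto Weinreb amide
Product: 16 alkene Weinreb amide (C1 arm is C(=CH2)CH2OSi(tBu)Ph2)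
Conditions: Cp2TiMe2, PhMe/THF, 65 °C, dark
Reagents that add atoms: dimethyltitanocene, [CH3-].[CH3-].[Ti+4].c1cc[cH-]c1.c1cc[cH-]c1
Why: Petasis methylenation (titanium methylidene, [2+2] with the ketone and cycloreversion) is chosen over a basic ylide because it is non-basic, so the enolisable C1–H is neither epimerised nor used to open the epoxide, and the hindered amide should react far more slowly than the ketone.

**Step 11**
Reactants: 16 alkene Weinreb amide
Product: 18 neopentyl aldehyde (fragment 3; C6 carries methyl and CHO), via aluminium hemiaminal 17 (not isolated)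
Conditions: iBu2AlH, THF, −78 to −40 °C; aq potassium sodium tartrate
Reagents that add atoms: none
Why: Hydride reduction of the Weinreb amide stops at the chelated aluminium hemiaminal, which releases the aldehyde only on work-up; the quaternary α-carbon cannot epimerise and the epoxide should be inert to iBu2AlH at low temperature.

**Step 12**
Reactants: 18 neopentyl aldehyde; 19 methyl 2-methyl-3-oxopentanoate (fragment 4)
Product: 21 δ-hydroxy β-keto ester (mixture at the carbinol carbon plus the two methine carbons), via keto ester dianion 20 (not isolated)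
Conditions: NaH, THF, 0 °C; n-BuLi, 0 °C; then 18, −78 °C; aq NH4Cl
Reagents that add atoms: none
Why: Aldol addition of the β-keto ester dianion through its more reactive γ-carbon to the non-enolisable aldehyde; the three new centres form as a mixture and are all removed in steps 13 to 15.

**Step 13**
Reactants: 21 δ-hydroxy β-keto ester
Product: 22 3,5-diketo ester (keto/enol tautomers)
Conditions: Dess–Martin periodinane, NaHCO3, CH2Cl2, rt
Reagents that add atoms: none
Why: Dess–Martin oxidation of the hindered secondary alcohol under buffered, non-acidic conditions compatible with the vinyl epoxide.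

**Step 14**
Reactants: 22 3,5-diketo ester
Product: 23 4-hydroxy-3,5-dimethyl-2H-pyran-2-one attached through its C6 to ring carbon C6
Conditions: DBU, PhMe, rt to 50 °C
Reagents that add atoms: none
Why: Base-mediated lactonisation, in which the enol oxygen of the ketone next to the quaternary carbon attacks the ester (acyl substitution closing the six-membered ring) with loss of methanol, removing the remaining stereorandom centres.

**Step 15**
Reactants: 23 4-hydroxy-2-pyranone
Product: 24 2-methoxy-3,5-dimethyl-4H-pyran-4-one silyl ether
Conditions: MeOTf (1.2 equiv), 2,6-di-tert-butyl-4-methylpyridine, CH2Cl2, 0 °C to rt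
Reagents that add atoms: methyl trifluoromethanesulfonate, COS(=O)(=O)C(F)(F)F
Why: O-Methylation with a hard methylating agent should occur at the most nucleophilic oxygen of the neutral hydroxypyranone, the C2 carbonyl oxygen (the 4-oxygen is flanked by two methyls), giving the 2-methoxy-4-pyranone after proton loss, while the hindered pyridine is not methylated and traps the acid that would open the vinyl epoxide.

**Step 16**
Reactants: 24 2-methoxy-4-pyranone silyl ether
Product: 25 allylic alcohol (C1 arm is C(=CH2)CH2OH)
Conditions: Bu4NF, THF, 0 °C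
Reagents that add atoms: none
Why: Fluoride-induced desilylation of the primary allylic silyl ether, to which the pyranone, the epoxide and the alkenes should be inert.

**Step 17**
Reactants: 25 allylic alcohol
Product: 26 2-substituted acrolein (fragment 5; C1 arm is C(=CH2)CHO)
Conditions: Dess–Martin periodinane, NaHCO3, CH2Cl2, 0 °C
Reagents that add atoms: none
Why: Dess–Martin oxidation of the primary allylic alcohol to the enal under buffered conditions, the enal being used at once because 2-substituted acroleins oligomerise.

**Step 18**
Reactants: 26 2-substituted acrolein; 27 pentan-3-one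
Product: 30 target CNP0233636.2, via boron enolate 28 (not isolated), via boron aldolate 29 (not isolated)
Conditions: 27, (+)-Ipc2BOTf [from (−)-α-pinene], iPr2NEt, CH2Cl2, −78 °C; 26, −78 to −20 °C; pH 7 buffer, MeOH, 30% H2O2, 0 °C
Reagents that add atoms: none
Why: Boron aldol reaction in which the (Z)-enol borinate of pentan-3-one adds through a chair Zimmerman–Traxler transition state to give the syn hydroxyl/methyl pair, while the isopinocampheyl ligands direct attack to the Re face of the enal and so set the (R) carbinol and (R) methyl centres under reagent control; buffered peroxide work-up cleaves the borinate without acid.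

**Compound list**
1 | (S)-5-(hydroxymethyl)dihydrofuran-2(3H)-one | OC[C@@H]1CCC(=O)O1 | starting material
2 | (S)-5-[(tert-butyldiphenylsilyl)oxymethyl]dihydrofuran-2(3H)-one | O=C1CC[C@@H](CO[Si](c5ccccc5)(c6ccccc6)C(C)(C)C)O1 | intermediate
3 | lithium enolate of 2 | [Li+].[O-]C1=CC[C@@H](CO[Si](c5ccccc5)(c6ccccc6)C(C)(C)C)O1 | intermediate (not isolated)
4 | (3R,5S)-5-[(tert-butyldiphenylsilyl)oxymethyl]-3-methyldihydrofuran-2(3H)-one (trans isomer drawn) | C[C@@H]1C[C@@H](CO[Si](c5ccccc5)(c6ccccc6)C(C)(C)C)OC1=O | intermediate
5 | lithium enolate of 4 | [Li+].[O-]C1=C(C)C[C@@H](CO[Si](c5ccccc5)(c6ccccc6)C(C)(C)C)O1 | intermediate (not isolated)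
6 | (3R,5S)-5-[(tert-butyldiphenylsilyl)oxymethyl]-3-methyl-3-(phenylselanyl)dihydrofuran-2(3H)-one | C[C@@]1([Se]c2ccccc2)C[C@@H](CO[Si](c5ccccc5)(c6ccccc6)C(C)(C)C)OC1=O | intermediate
7 | selenoxide of 6 (mixture at selenium) | C[C@@]1([Se](=O)c2ccccc2)C[C@@H](CO[Si](c5ccccc5)(c6ccccc6)C(C)(C)C)OC1=O | intermediate (not isolated)
8 | (S)-5-[(tert-butyldiphenylsilyl)oxymethyl]-3-methylfuran-2(5H)-one, fragment 1 | CC1=C[C@@H](CO[Si](c5ccccc5)(c6ccccc6)C(C)(C)C)OC1=O | intermediate
9 | 3,5-dibromo-2H-pyran-2-one | O=c1occ(Br)cc1Br | starting material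
10 | 3,5-dimethyl-2H-pyran-2-one, fragment 2 | Cc1coc(=O)c(C)c1 | intermediate
11 | bridged lactone adduct (2-oxabicyclo[2.2.2]octenone fused to the γ-lactone; endo isomer drawn, the other bridge isomers behave alike) | O=C1O[C@H](CO[Si](c5ccccc5)(c6ccccc6)C(C)(C)C)[C@H]2[C@]3(C)C(=O)O[C@@H](C(C)=C3)[C@@]12C | intermediate (not isolated)
12 | cis-fused diene lactone, (3S)-3-[(tert-butyldiphenylsilyl)oxymethyl]-4,6,7a-trimethyl-3a,7a-dihydroisobenzofuran-1(3H)-one, silyloxymethyl anti to the carbocycle | O=C1O[C@H](CO[Si](c5ccccc5)(c6ccccc6)C(C)(C)C)[C@H]2C(C)=CC(C)=C[C@@]12C | intermediate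
13 | vinyl epoxide lactone (4,5-epoxide of 12, oxygen anti to the lactone ring) | O=C1O[C@H](CO[Si](c5ccccc5)(c6ccccc6)C(C)(C)C)[C@H]2[C@]3(C)O[C@@H]3C(C)=C[C@@]12C | intermediate
14 | hydroxy Weinreb amide | O[C@H](CO[Si](c5ccccc5)(c6ccccc6)C(C)(C)C)[C@H]1[C@]2(C)O[C@@H]2C(C)=C[C@@]1(C)C(=O)N(C)OC | intermediate
15 | keto Weinreb amide | O=C(CO[Si](c5ccccc5)(c6ccccc6)C(C)(C)C)[C@H]1[C@]2(C)O[C@@H]2C(C)=C[C@@]1(C)C(=O)N(C)OC | intermediate
16 | alkene Weinreb amide | C=C(CO[Si](c5ccccc5)(c6ccccc6)C(C)(C)C)[C@H]1[C@]2(C)O[C@@H]2C(C)=C[C@@]1(C)C(=O)N(C)OC | intermediate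
17 | aluminium hemiaminal of 16 (mixture at the new carbon) | C=C(CO[Si](c5ccccc5)(c6ccccc6)C(C)(C)C)[C@H]1[C@]2(C)O[C@@H]2C(C)=C[C@@]1(C)C(O[Al](CC(C)C)CC(C)C)N(C)OC | intermediate (not isolated)
18 | neopentyl aldehyde with the 1,1-disubstituted alkene arm, fragment 3 | C=C(CO[Si](c5ccccc5)(c6ccccc6)C(C)(C)C)[C@H]1[C@]2(C)O[C@@H]2C(C)=C[C@@]1(C)C=O | intermediate
19 | methyl 2-methyl-3-oxopentanoate, fragment 4 | CCC(=O)C(C)C(=O)OC | starting material
20 | sodium lithium dianion of 19 | [Na+].[Li+].CC=C([O-])C(C)=C([O-])OC | intermediate (not isolated)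
21 | δ-hydroxy β-keto ester (mixture at three centres) | C=C(CO[Si](c5ccccc5)(c6ccccc6)C(C)(C)C)[C@H]1[C@]2(C)O[C@@H]2C(C)=C[C@@]1(C)C(O)C(C)C(=O)C(C)C(=O)OC | intermediate
22 | 3,5-diketo ester | C=C(CO[Si](c5ccccc5)(c6ccccc6)C(C)(C)C)[C@H]1[C@]2(C)O[C@@H]2C(C)=C[C@@]1(C)C(=O)C(C)C(=O)C(C)C(=O)OC | intermediate
23 | 4-hydroxy-3,5-dimethyl-2-pyranone on ring carbon C6 | C=C(CO[Si](c5ccccc5)(c6ccccc6)C(C)(C)C)[C@H]1[C@]2(C)O[C@@H]2C(C)=C[C@@]1(C)c1oc(=O)c(C)c(O)c1C | intermediate
24 | 2-methoxy-3,5-dimethyl-4-pyranone silyl ether | C=C(CO[Si](c5ccccc5)(c6ccccc6)C(C)(C)C)[C@H]1[C@]2(C)O[C@@H]2C(C)=C[C@@]1(C)c1oc(OC)c(C)c(=O)c1C | intermediate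
25 | allylic alcohol | C=C(CO)[C@H]1[C@]2(C)O[C@@H]2C(C)=C[C@@]1(C)c1oc(OC)c(C)c(=O)c1C | intermediate
26 | 2-substituted acrolein, fragment 5 | C=C(C=O)[C@H]1[C@]2(C)O[C@@H]2C(C)=C[C@@]1(C)c1oc(OC)c(C)c(=O)c1C | intermediate
27 | pentan-3-one | CCC(=O)CC | starting material
28 | (Z)-pent-2-en-3-yl diisopinocampheylborinate ((+)-Ipc series) | C/C=C(/CC)OB([C@H]1C[C@H]2C[C@@H]([C@@H]1C)C2(C)C)[C@H]1C[C@H]2C[C@@H]([C@@H]1C)C2(C)C | intermediate (not isolated)
29 | diisopinocampheylboron aldolate of the target | C=C([C@H](OB([C@H]3C[C@H]4C[C@@H]([C@@H]3C)C4(C)C)[C@H]3C[C@H]4C[C@@H]([C@@H]3C)C4(C)C)[C@@H](C)C(=O)CC)[C@H]1[C@]2(C)O[C@@H]2C(C)=C[C@@]1(C)c1oc(OC)c(C)c(=O)c1C | intermediate (not isolated)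
30 | CNP0233636.2 (syn aldol, (R) carbinol and (R) methyl in the side chain) | C=C([C@H](O)[C@@H](C)C(=O)CC)[C@H]1[C@]2(C)O[C@@H]2C(C)=C[C@@]1(C)c1oc(OC)c(C)c(=O)c1C | target

**Step count**
Total: 18 steps. Longest linear sequence: 17 steps (steps 1–4 and 6–18, from 1 to 30); step 5 is a one-step side branch.

**Steps most likely to fail**

Step 6. The cycloaddition may stall (trisubstituted dienophile, unactivated pyranone). The partners may also combine in the reverse orientation (butenolide β-carbon to pyranone C6), because the two ring methyls of 10 electronically favour that mode and only the steric term opposes it. Fallback, setting out from 8 and returning at 12: the carbocycle is closed with an acyclic 1-silyloxy diene whose oxygen fixes the orientation. (E)-2-Methylpent-2-enal F1 (bought) is converted with Me3SiCl, Et3N and catalytic ZnCl2 into (1E,3E)-2-methyl-1-(trimethylsilyloxy)penta-1,3-diene F2. Thermal Diels–Alder reaction of F2 with 8 (PhMe, sealed tube, 130 °C) should again occur anti to the silyloxymethyl group, with the oxygen-bearing diene terminus bonding to the methyl-bearing α-carbon, to give the cyclohexene silyl ether F3 (its two extra centres are removed later). Mild acid hydrolysis gives the allylic alcohol F4. Acid-catalysed 1,4-dehydration (camphorsulfonic acid, PhMe, 60 °C) through the allyl cation, which can lose a proton only from the methyl-bearing CH, leads to 12.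

Step 7. Oxygen may be delivered to the other ring double bond or to the concave face, or the diene may be oxidised twice. Fallback, setting out from 12 and returning at 16: the epoxide is introduced only after the lactone has been opened. Aminolysis, oxidation and methylenation under the conditions of steps 8 to 10 give in turn the diene hydroxy amide F5, the diene keto amide F6 and the triene amide F7. In F7 both carbon arms stand on one face of a monocyclic diene, and the amide-bearing quaternary carbon screens the neighbouring double bond. Dimethyldioxirane is therefore expected to oxidise the ring double bond next to C1 anti to both arms, giving 16. This order also keeps the epoxide away from the ketone stage.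

Step 18. Reagent control over the face of the hindered enal may be incomplete (opposing substrate bias), and the 2-substituted acrolein may oligomerise before it is trapped. Fallback, setting out from 26 and returning at 30: auxiliary control replaces reagent control. Evans syn aldol of 26 with (R)-4-benzyl-3-propionyloxazolidin-2-one F8 (bought; Bu2BOTf, iPr2NEt, CH2Cl2, −78 to 0 °C) should give the imide F9 with the required syn (R,R) pair. Transamidation with the amide preformed from Me3Al and MeONHMe·HCl (CH2Cl2, −20 °C) gives the β-hydroxy Weinreb amide F10. EtMgBr (THF, −20 to 0 °C) then gives 30.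

**Further compounds**
F1 | step 6 | (E)-2-methylpent-2-enal | CC/C=C(\C)C=O
F2 | step 6 | (1E,3E)-2-methyl-1-(trimethylsilyloxy)penta-1,3-diene | C[Si](C)(C)O/C=C(C)/C=C/C
F3 | step 6 | cyclohexene silyl ether, cis-fused lactone with 7-trimethylsilyloxy and 4,6,7a-trimethyl groups | O=C1O[C@H](CO[Si](c5ccccc5)(c6ccccc6)C(C)(C)C)[C@H]2C(C)C=C(C)C(O[Si](C)(C)C)[C@@]12C
F4 | step 6 | allylic alcohol, 7-hydroxy analogue of F3 | O=C1O[C@H](CO[Si](c5ccccc5)(c6ccccc6)C(C)(C)C)[C@H]2C(C)C=C(C)C(O)[C@@]12C
F5 | step 7 | diene hydroxy Weinreb amide | O[C@H](CO[Si](c5ccccc5)(c6ccccc6)C(C)(C)C)[C@H]1C(C)=CC(C)=C[C@@]1(C)C(=O)N(C)OC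
F6 | step 7 | diene keto Weinreb amide | O=C(CO[Si](c5ccccc5)(c6ccccc6)C(C)(C)C)[C@H]1C(C)=CC(C)=C[C@@]1(C)C(=O)N(C)OC
F7 | step 7 | triene Weinreb amide | C=C(CO[Si](c5ccccc5)(c6ccccc6)C(C)(C)C)[C@H]1C(C)=CC(C)=C[C@@]1(C)C(=O)N(C)OC
F8 | step 18 | (R)-4-benzyl-3-propionyloxazolidin-2-one | CCC(=O)N1[C@H](Cc2ccccc2)COC1=O
F9 | step 18 | Evans syn aldol imide | C=C([C@H](O)[C@@H](C)C(=O)N3[C@H](Cc4ccccc4)COC3=O)[C@H]1[C@]2(C)O[C@@H]2C(C)=C[C@@]1(C)c1oc(OC)c(C)c(=O)c1C
F10 | step 18 | β-hydroxy Weinreb amide | C=C([C@H](O)[C@@H](C)C(=O)N(C)OC)[C@H]1[C@]2(C)O[C@@H]2C(C)=C[C@@]1(C)c1oc(OC)c(C)c(=O)c1C
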